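**Strategy.** Ring A is disconnected at C8–C8a and C4a–C5. This works because ring A is a fully substituted phloroglucinol: C5(OH)–C6(Me)–C7(OH)–C8(prenyl) is a γ-prenylated methyl 2-methylacetoacetate, and C4a=C8a is the enol-ether alkene of a 2-aryl-2,3-dihydropyran-4-one (ring C) that already carries the (2S) centre. One thermal Diels–Alder/aromatisation between the bis(trimethylsilyl) dienol ether 13 and the 5-phenylsulfinyl dihydropyranone 8 forms both bonds, closes ring A and places every ring-A substituent, so no choice between ortho hydroxyls arises. C2 comes from an asymmetric hetero-Diels–Alder reaction of 4-silyloxybenzaldehyde; the sulfoxide is both activator and traceless leaving group.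

Key step: step 9

**Remarks before the route**
- Assumption: the (S)-BINOL–Ti(OiPr)4 catalyst is taken to give the (2S)-dihydropyranone; if the first batch shows the opposite sense, (R)-BINOL is used and nothing else changes.
- Structure check: the (2S) descriptor holds for 5, 8, 16 and 17 (O1 > aryl > C3 > H throughout), and the diene and dienophile map onto the target without correction.
- Atom map of step 9: diene C1 → C5, C2 → C6 (methyl), C3 → C7, C4 → C8 (diene C5–C8 is the prenyl group); pyranone C5 → C4a, C6 → C8a, C2 → C2.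
- Precursor design:
  - (a) The 4'-oxygen is kept as the TBS ether, so ring B cannot open the benzylic C2–O1 bond through a quinone methide.
  - (b) Sulfur is introduced with an amine base only and oxidised last, because keto sulfoxide 8 is the most base-sensitive compound; 8 is used as the mixture of sulfur epimers.
  - (c) Diene 13 is used fresh, in excess and without Lewis acid; the excess also traps the benzenesulfenic acid released.

**Route**

Step 1
Reactants: 1 4-hydroxybenzaldehyde
Product: 2 4-(tert-butyldimethylsilyloxy)benzaldehyde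
Conditions: TBSCl, imidazole, DMF, 0 °C → rt
Reagents that add atoms: tert-butyldimethylsilyl chloride, CC(C)(C)[Si](C)(C)Cl
Why: Imidazole-promoted O-silylation of a phenol (Corey silylation) is selective and gives an aryl silyl ether that should survive every later step that is free of fluoride and inorganic base.

Step 2
Reactants: 2 4-(tert-butyldimethylsilyloxy)benzaldehyde; 3 Danishefsky's diene, (E)-1-methoxy-3-(trimethylsilyloxy)buta-1,3-diene
Product: 5 (2S)-2-[4-(tert-butyldimethylsilyloxy)phenyl]-2,3-dihydro-4H-pyran-4-one, via open-chain silyl aldol adduct 4 (not isolated)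
Conditions: (S)-1,1′-bi-2-naphthol (20 mol%), Ti(OiPr)4 (10 mol%), 4 Å MS, Et2O, −20 °C; then CF3CO2H, CH2Cl2, 0 °C
Reagents that add atoms: none
Why: Catalytic asymmetric hetero-Diels–Alder reaction in its Mukaiyama-aldol/cyclisation mode, in which the diene terminus adds to one enantiotopic face of the titanium-bound aldehyde and acid then closes ring C with loss of methanol; the C2 stereocentre is set by the chiral Ti–BINOL complex (catalyst control).

Step 3
Reactants: 5 (2S)-2-[4-(tert-butyldimethylsilyloxy)phenyl]-2,3-dihydro-4H-pyran-4-one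
Product: 6 (2S)-2-[4-(tert-butyldimethylsilyloxy)phenyl]-5-iodo-2,3-dihydro-4H-pyran-4-one
Conditions: I2, pyridine, CH2Cl2, 0 °C → rt; aq. Na2S2O3
Reagents that add atoms: iodine, [I][I]
Why: The α-carbon C5 of the vinylogous ester is its nucleophilic position, so iodine/pyridine α-iodination of the enone (Johnson-type iodination) should give the 5-iodide without touching C2.

Step 4
Reactants: 6 (2S)-2-[4-(tert-butyldimethylsilyloxy)phenyl]-5-iodo-2,3-dihydro-4H-pyran-4-one
Product: 7 (2S)-2-[4-(tert-butyldimethylsilyloxy)phenyl]-5-(phenylsulfanyl)-2,3-dihydro-4H-pyran-4-one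
Conditions: PhSH, Pd2(dba)3 (2.5 mol%), Xantphos [4,5-bis(diphenylphosphino)-9,9-dimethylxanthene] (5 mol%), iPr2NEt, 1,4-dioxane, 80 °C
Reagents that add atoms: thiophenol, Sc1ccccc1
Why: Palladium-catalysed C–S cross-coupling (Migita-type thiolation) of the α-iodoenone, which undergoes fast oxidative addition, needs only a tertiary amine base and so should spare the aryl silyl ether and the base-sensitive C2–O1 bond.

Step 5
Reactants: 7 (2S)-2-[4-(tert-butyldimethylsilyloxy)phenyl]-5-(phenylsulfanyl)-2,3-dihydro-4H-pyran-4-one
Product: 8 (2S)-2-[4-(tert-butyldimethylsilyloxy)phenyl]-5-(phenylsulfinyl)-2,3-dihydro-4H-pyran-4-one (mixture of both sulfur epimers)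
Conditions: mCPBA (1.0 equiv), NaHCO3, CH2Cl2, −78 → −40 °C
Reagents that add atoms: meta-chloroperoxybenzoic acid, OOC(=O)c1cccc(Cl)c1
Why: Chemoselective sulfide-to-sulfoxide oxidation with one equivalent of peracid at low temperature should stop at the sulfoxide, since the electron-poor push–pull alkene is inert to mCPBA; the new sulfur stereocentre is left uncontrolled because sulfur is lost in step 9.

Step 6
Reactants: 9 methyl 2-methylacetoacetate (methyl 2-methyl-3-oxobutanoate); 10 prenyl bromide (1-bromo-3-methylbut-2-ene)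
Product: 11 methyl 2,7-dimethyl-3-oxooct-6-enoate (racemic at C2)
Conditions: NaH, THF, 0 °C; n-BuLi, 0 °C; 10, 0 °C → rt; then 1 M HCl
Reagents that add atoms: none
Why: Weiler dianion alkylation, in which the more basic γ-carbanion of the sodium/lithium dianion is alkylated by the allylic bromide in an SN2 reaction, should give only the γ-prenylated β-keto ester.

Step 7
Reactants: 11 methyl 2,7-dimethyl-3-oxooct-6-enoate
Product: 12 methyl 2,7-dimethyl-3-(trimethylsilyloxy)octa-2,6-dienoate (E/Z mixture)
Conditions: TMSCl, Et3N, toluene, rt, 72 h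
Reagents that add atoms: chlorotrimethylsilane, C[Si](C)(C)Cl
Why: Soft enolisation and O-silylation of the β-keto ester gives the conjugated silyl enol ether, the standard first stage of a 1,3-bis(silyloxy)diene synthesis.

Step 8
Reactants: 12 methyl 2,7-dimethyl-3-(trimethylsilyloxy)octa-2,6-dienoate
Product: 13 1-methoxy-2,7-dimethyl-1,3-bis(trimethylsilyloxy)octa-1,3,6-triene (geometric mixture, expected mainly 3Z)
Conditions: LDA (lithium diisopropylamide), THF, −78 °C; TMSCl, −78 °C → rt; hexane, filtration under argon
Reagents that add atoms: chlorotrimethylsilane, C[Si](C)(C)Cl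
Why: Kinetic γ-deprotonation of the silyloxy enoate gives the ester dienolate, which is O-silylated to the 1,3-bis(silyloxy)diene (Chan-type diene synthesis), with the prenyl methylene expected on the outer side of the s-cis diene.

Step 9
Reactants: 8 (2S)-2-[4-(tert-butyldimethylsilyloxy)phenyl]-5-(phenylsulfinyl)-2,3-dihydro-4H-pyran-4-one; 13 1-methoxy-2,7-dimethyl-1,3-bis(trimethylsilyloxy)octa-1,3,6-triene
Product: 16 (2S)-4'-O-tert-butyldimethylsilyl-6-methyl-8-prenylnaringenin, via sulfinyl cycloadduct 14 (not isolated), via 7-O-trimethylsilyl flavanone 15 (not isolated)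
Conditions: 13 (2.5 equiv), toluene, rt → 80 °C; then 0.5 M HCl, THF, 0 °C
Reagents that add atoms: none
Why: In a normal-electron-demand Diels–Alder reaction the nucleophilic, prenyl-bearing diene terminus C4 bonds to C8a (the β-carbon of the keto sulfoxide) and the ketene-acetal carbon C1 bonds to C4a, either concertedly but asynchronously or by Mukaiyama–Michael addition followed by ring closure; adduct 14 then loses benzenesulfenic acid by thermal syn-elimination (the sulfinyl group and C8a–H are cis because the alkene geometry is conserved), the C5 ketal collapses with loss of methoxytrimethylsilane, and the C8–H dienone tautomerises to the phenol. The closest known reaction type is the cycloaddition–aromatisation of 1-alkoxy-1,3-bis(silyloxy)dienes with sulfinyl-activated enones, sulfinylquinones and 3-sulfinylchromones, of which the non-benzo-fused dihydropyranone 8 is a close analogue. Ring A is closed as a six-membered carbocycle by intermolecular [4+2] annulation forming C8–C8a and C4a–C5 (in the stepwise limit the second bond forms by 6-exo-trig attack on the ester-derived carbon). No new stereocentre survives, since the sp3 centres of 14 are erased on aromatisation, and C2 is a spectator whose C–O bond and neighbouring CH2 are untouched under neutral conditions. The step needs regioselectivity, which follows from matching the diene polarisation (C4 most nucleophilic) with the doubly activated alkene (C8a most electrophilic), and chemoselectivity against expulsion of O1 from C8a, which is secured by the absence of Lewis acid or base and by C4a being quaternary in 14, so that only the sulfoxide can leave.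

Step 10
Reactants: 16 (2S)-4'-O-tert-butyldimethylsilyl-6-methyl-8-prenylnaringenin
Product: 17 6-methyl-8-prenylnaringenin, (2S)-5,7-dihydroxy-2-(4-hydroxyphenyl)-6-methyl-8-(3-methylbut-2-en-1-yl)chroman-4-one
Conditions: HF·pyridine, pyridine, THF, 0 °C → rt
Reagents that add atoms: none
Why: Fluoride-mediated cleavage of the aryl silyl ether with buffered HF·pyridine avoids the phenoxide-induced ring opening to the chalcone that would racemise C2, and is mild enough to leave the prenyl group uncyclised.

**Compound list**

1 | 4-hydroxybenzaldehyde | O=Cc1ccc(O)cc1 | starting material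
2 | 4-(tert-butyldimethylsilyloxy)benzaldehyde | O=Cc1ccc(O[Si](C)(C)C(C)(C)C)cc1 | intermediate
3 | Danishefsky's diene, (E)-1-methoxy-3-(trimethylsilyloxy)buta-1,3-diene | CO/C=C/C(=C)O[Si](C)(C)C | starting material
4 | (1E,5S)-5-[4-(tert-butyldimethylsilyloxy)phenyl]-1-methoxy-5-(trimethylsilyloxy)pent-1-en-3-one (not isolated) | CO/C=C/C(=O)C[C@H](O[Si](C)(C)C)c1ccc(O[Si](C)(C)C(C)(C)C)cc1 | intermediate
5 | (2S)-2-[4-(tert-butyldimethylsilyloxy)phenyl]-2,3-dihydro-4H-pyran-4-one | O=C1C[C@@H](c2ccc(O[Si](C)(C)C(C)(C)C)cc2)OC=C1 | intermediate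
6 | (2S)-2-[4-(tert-butyldimethylsilyloxy)phenyl]-5-iodo-2,3-dihydro-4H-pyran-4-one | O=C1C[C@@H](c2ccc(O[Si](C)(C)C(C)(C)C)cc2)OC=C1I | intermediate
7 | (2S)-2-[4-(tert-butyldimethylsilyloxy)phenyl]-5-(phenylsulfanyl)-2,3-dihydro-4H-pyran-4-one | O=C1C[C@@H](c2ccc(O[Si](C)(C)C(C)(C)C)cc2)OC=C1Sc1ccccc1 | intermediate
8 | (2S)-2-[4-(tert-butyldimethylsilyloxy)phenyl]-5-(phenylsulfinyl)-2,3-dihydro-4H-pyran-4-one (both sulfur epimers) | O=C1C[C@@H](c2ccc(O[Si](C)(C)C(C)(C)C)cc2)OC=C1S(=O)c1ccccc1 | intermediate
9 | methyl 2-methylacetoacetate | COC(=O)C(C)C(C)=O | starting material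
10 | prenyl bromide | CC(C)=CCBr | starting material
11 | methyl 2,7-dimethyl-3-oxooct-6-enoate (racemic at C2) | COC(=O)C(C)C(=O)CCC=C(C)C | intermediate
12 | methyl 2,7-dimethyl-3-(trimethylsilyloxy)octa-2,6-dienoate (E/Z mixture) | COC(=O)C(C)=C(O[Si](C)(C)C)CCC=C(C)C | intermediate
13 | 1-methoxy-2,7-dimethyl-1,3-bis(trimethylsilyloxy)octa-1,3,6-triene (geometric mixture) | COC(O[Si](C)(C)C)=C(C)C(O[Si](C)(C)C)=CCC=C(C)C | intermediate
14 | (2S)-2-[4-(tert-butyldimethylsilyloxy)phenyl]-5-methoxy-6-methyl-8-prenyl-4a-(phenylsulfinyl)-5,7-bis(trimethylsilyloxy)-2,3,4a,5,8,8a-hexahydro-4H-chromen-4-one (diastereomer mixture at C4a, C5, C8, C8a and sulfur; not isolated) | COC1(O[Si](C)(C)C)C(C)=C(O[Si](C)(C)C)C(CC=C(C)C)C2O[C@H](c3ccc(O[Si](C)(C)C(C)(C)C)cc3)CC(=O)C12S(=O)c1ccccc1 | intermediate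
15 | (2S)-2-[4-(tert-butyldimethylsilyloxy)phenyl]-5-hydroxy-6-methyl-8-prenyl-7-(trimethylsilyloxy)chroman-4-one (not isolated) | CC(C)=CCc1c(O[Si](C)(C)C)c(C)c(O)c2c1O[C@H](c1ccc(O[Si](C)(C)C(C)(C)C)cc1)CC2=O | intermediate
16 | (2S)-4'-O-tert-butyldimethylsilyl-6-methyl-8-prenylnaringenin, (2S)-2-[4-(tert-butyldimethylsilyloxy)phenyl]-5,7-dihydroxy-6-methyl-8-(3-methylbut-2-en-1-yl)chroman-4-one | CC(C)=CCc1c(O)c(C)c(O)c2c1O[C@H](c1ccc(O[Si](C)(C)C(C)(C)C)cc1)CC2=O | intermediate
17 | 6-methyl-8-prenylnaringenin, (2S)-5,7-dihydroxy-2-(4-hydroxyphenyl)-6-methyl-8-(3-methylbut-2-en-1-yl)chroman-4-one | CC(C)=CCc1c(O)c(C)c(O)c2c1O[C@H](c1ccc(O)cc1)CC2=O | target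

**Step count.** Total: 10 steps. Longest linear sequence: 7 steps (steps 1–5, 9, 10 from 4-hydroxybenzaldehyde); the diene branch is steps 6–8.

**Steps most likely to fail**

1. Step 9. Bond formation at the hindered, prenyl-substituted diene terminus may be too slow. Silyl transfer from the diene to the sulfinyl oxygen (Pummerer-type loss of the dienophile) or conjugate addition without ring closure could then take over. The fallback sets out from 8 and 9 and returns at 16; it moves the prenyl group to a separate step after the annulation. Methyl 2-methylacetoacetate 9 would be silylated (Et3N, TMSCl) to methyl 2-methyl-3-(trimethylsilyloxy)but-2-enoate F1 and then (LDA, TMSCl) to 1-methoxy-2-methyl-1,3-bis(trimethylsilyloxy)buta-1,3-diene F2, whose terminus is an unhindered CH2. Heating F2 with 8 in toluene should give, through the sulfinyl cycloadduct F3 and the 7-O-trimethylsilyl ether F4 (neither isolated), (2S)-4'-O-tert-butyldimethylsilyl-6-methylnaringenin F5. C8 is the only free ring-A carbon of F5, so Friedel–Crafts-type nuclear prenylation (2-methylbut-3-en-2-ol, BF3·OEt2, dioxane, rt) should give 16 with no regiochemical choice, at the cost of a step of modest efficiency. This fallback answers steric retardation only; it would not help if the dihydropyranone itself proved an inert dienophile.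

2. Step 4. Thiolate may poison the palladium catalyst or add reversibly to C6 with ring opening, leading to protodeiodination or erosion of the C2 configuration. The fallback sets out from 5 and returns at 7, bypassing 6 and all cross-coupling. Benzenesulfenyl chloride (prepared separately from diphenyl disulfide and SO2Cl2) would add across the enol-ether alkene in CH2Cl2 at −78 °C to give (2S)-2-[4-(tert-butyldimethylsilyloxy)phenyl]-6-chloro-5-(phenylsulfanyl)tetrahydro-4H-pyran-4-one F6 (not isolated). Et3N would then remove HCl by E1cB elimination to give 7.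

3. Step 2. The electron-rich aldehyde may bind and react sluggishly at titanium, so that uncatalysed background addition lowers facial selectivity. The fallback sets out from 2 and returns at 5. It replaces Lewis-acid aldol/cyclisation by a hydrogen-bond-catalysed concerted cycloaddition with a far more reactive amino siloxy diene. Aldehyde 2 and 1-(dimethylamino)-3-(tert-butyldimethylsilyloxy)buta-1,3-diene would be combined in toluene at −40 °C with the enantiomer of α,α,α′,α′-tetra(1-naphthyl)-2,2-dimethyl-1,3-dioxolane-4,5-dimethanol (a TADDOL diol) that shields the unwanted face. This should give (6S)-6-[4-(tert-butyldimethylsilyloxy)phenyl]-4-(tert-butyldimethylsilyloxy)-N,N-dimethyl-3,6-dihydro-2H-pyran-2-amine F7 (not isolated), which acetyl chloride at −78 °C converts into 5.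

**Further compounds**

F1 | step 9 | methyl 2-methyl-3-(trimethylsilyloxy)but-2-enoate | COC(=O)C(C)=C(C)O[Si](C)(C)C
F2 | step 9 | 1-methoxy-2-methyl-1,3-bis(trimethylsilyloxy)buta-1,3-diene | COC(O[Si](C)(C)C)=C(C)C(=C)O[Si](C)(C)C
F3 | step 9 | (2S)-2-[4-(tert-butyldimethylsilyloxy)phenyl]-5-methoxy-6-methyl-4a-(phenylsulfinyl)-5,7-bis(trimethylsilyloxy)-2,3,4a,5,8,8a-hexahydro-4H-chromen-4-one (diastereomer mixture) | COC1(O[Si](C)(C)C)C(C)=C(O[Si](C)(C)C)CC2O[C@H](c3ccc(O[Si](C)(C)C(C)(C)C)cc3)CC(=O)C12S(=O)c1ccccc1
F4 | step 9 | (2S)-2-[4-(tert-butyldimethylsilyloxy)phenyl]-5-hydroxy-6-methyl-7-(trimethylsilyloxy)chroman-4-one | Cc1c(O[Si](C)(C)C)cc2O[C@H](c3ccc(O[Si](C)(C)C(C)(C)C)cc3)CC(=O)c2c1O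
F5 | step 9 | (2S)-4'-O-tert-butyldimethylsilyl-6-methylnaringenin | Cc1c(O)cc2O[C@H](c3ccc(O[Si](C)(C)C(C)(C)C)cc3)CC(=O)c2c1O
F6 | step 4 | (2S)-2-[4-(tert-butyldimethylsilyloxy)phenyl]-6-chloro-5-(phenylsulfanyl)tetrahydro-4H-pyran-4-one (diastereomer mixture at C5 and C6) | O=C1C[C@@H](c2ccc(O[Si](C)(C)C(C)(C)C)cc2)OC(Cl)C1Sc1ccccc1
F7 | step 2 | (6S)-6-[4-(tert-butyldimethylsilyloxy)phenyl]-4-(tert-butyldimethylsilyloxy)-N,N-dimethyl-3,6-dihydro-2H-pyran-2-amine (either C2 epimer) | CN(C)C1CC(O[Si](C)(C)C(C)(C)C)=C[C@@H](c2ccc(O[Si](C)(C)C(C)(C)C)cc2)O1
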